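**Retrosynthetic overview**
1. Last disconnection: all four C–O bonds of the tetramethoxy core (two aryl C–OMe bonds by chloride replacement on a quinone, two O–CH3 bonds by reductive O-methylation of the quinone oxygens), leading back to a 2,5-dichloro-3,6-di(indolyl)-1,4-benzoquinone. This one-flask C–O endgame is the key step.
2. The dichloroquinone is cut at a quinone–indole C–C bond into 5-prenylindole and a mono(indolyl)dichloroquinone (conjugate addition, then dehydrogenation).
3. The mono(indolyl)dichloroquinone comes the same way from indole and 2,5-dichloro-1,4-benzoquinone.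
4. 5-Prenylindole comes from 5-bromoindole by Stille prenylation.
5. No ring is built: both indoles and the six-membered core are bought intact; the core travels as a quinone and becomes the benzene ring only in the last step.

Assumption: the target has no stereocentre, no stereogenic double bond and no configurationally stable axis (the aryl–indole bonds are taken to rotate at room temperature), so it is achiral and no stereocontrol is needed.

**Route**

Step 1
Reactants: 1 5-bromo-1H-indole; 2 tributyl(3-methylbut-2-en-1-yl)stannane
Product: 3 5-(3-methylbut-2-en-1-yl)-1H-indole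
Conditions: Pd(PPh3)4 (5 mol%), degassed DMF, 100 °C
Reagents that add atoms: none
Why: Stille coupling, in which oxidative addition of the aryl bromide to zerovalent palladium, transmetalation of the prenylstannane at its tin-bearing carbon and reductive elimination deliver the linear prenyl arene while the free indole N–H is tolerated under these neutral conditions.

Step 2
Reactants: 4 1H-indole; 5 2,5-dichloro-1,4-benzoquinone
Product: 7 2,5-dichloro-3-(1H-indol-3-yl)-1,4-benzoquinone, via indolylhydroquinone 6 (not isolated)
Conditions: conc. HCl (cat.), THF, rt; then DDQ (1.0 equiv), rt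
Reagents that add atoms: none
Why: Acid-promoted Michael-type (Friedel–Crafts) addition of indole C3 to the unsubstituted carbon of the activated quinone gives a hydroquinone that cannot add a second indole, and DDQ dehydrogenation then restores the quinone with both chlorines kept as leaving groups for the endgame.

Step 3
Reactants: 7 2,5-dichloro-3-(1H-indol-3-yl)-1,4-benzoquinone; 3 5-(3-methylbut-2-en-1-yl)-1H-indole
Product: 9 2,5-dichloro-3-(1H-indol-3-yl)-6-[5-(3-methylbut-2-en-1-yl)-1H-indol-3-yl]-1,4-benzoquinone, via bis(indolyl)hydroquinone 8 (not isolated)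
Conditions: AcOH, 40 °C; then DDQ (1.0 equiv), THF, rt
Reagents that add atoms: none
Why: The same Michael-type addition followed by DDQ dehydrogenation, now at the only unsubstituted carbon of 7 so that the two indoles must end up para to each other, with acetic acid as a promoter mild enough to leave the trisubstituted prenyl alkene intact.

Step 4
Reactants: 9 2,5-dichloro-3-(1H-indol-3-yl)-6-[5-(3-methylbut-2-en-1-yl)-1H-indol-3-yl]-1,4-benzoquinone
Product: 13 3-[4-(1H-indol-3-yl)-2,3,5,6-tetramethoxyphenyl]-5-(3-methylbut-2-en-1-yl)-1H-indole, via dimethoxyquinone 10 (not isolated), via aryl dimethyl phosphate 11 (not isolated), via sodium aryloxide 12 (not isolated)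
Conditions: NaOMe (2.1 equiv), THF/MeOH, 0 to 50 °C; then P(OMe)3 (1.3 equiv), 60 °C; then NaOMe (1.0 equiv), rt; then Me2SO4 (1.5 equiv), rt; under argon
Reagents that add atoms: sodium methoxide [Na+].[O-]C; trimethyl phosphite COP(OC)OC; dimethyl sulfate COS(=O)(=O)OC
Why: Proposed new method: one-flask reductive tetramethoxylation, in which methoxide first replaces both vinylogous acyl chlorides of the quinone by addition–elimination (two aryl C–O bonds), trimethyl phosphite then attacks a carbonyl oxygen of the resulting dimethoxyquinone with aromatisation as the driving force to give an aryloxytrimethoxyphosphonium phenoxide whose phenoxide oxygen is methylated by Arbuzov-type demethylation of the phosphonium (reduction and the third C–O bond in one event, without a free air-sensitive hydroquinone dianion and without water that would hydrolyse the vinylogous esters), and methoxide finally transesterifies the aryl dimethyl phosphate at phosphorus so that the released aryloxide is capped by dimethyl sulfate in a Williamson-type step (fourth C–O bond); the closest known reaction type is the Perkow-type oxyphilic addition of trialkyl phosphites to simple p-quinones giving 4-alkoxyaryl dialkyl phosphates, which has not been shown on a 2,5-dialkoxy-3,6-di(indolyl)quinone or merged with quinone substitution and phosphate-to-ether exchange.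

**Compound list**

1 | 5-bromo-1H-indole | Brc1ccc2[nH]ccc2c1 | starting material
2 | tributyl(3-methylbut-2-en-1-yl)stannane (prenyltributyltin) | CCCC[Sn](CCCC)(CCCC)CC=C(C)C | starting material
3 | 5-(3-methylbut-2-en-1-yl)-1H-indole (5-prenylindole) | CC(C)=CCc1ccc2[nH]ccc2c1 | intermediate
4 | 1H-indole | c1ccc2[nH]ccc2c1 | starting material
5 | 2,5-dichloro-1,4-benzoquinone | O=C1C=C(Cl)C(=O)C=C1Cl | starting material
6 | 2,5-dichloro-3-(1H-indol-3-yl)benzene-1,4-diol | Oc1cc(Cl)c(O)c(-c2c[nH]c3ccccc23)c1Cl | intermediate
7 | 2,5-dichloro-3-(1H-indol-3-yl)-1,4-benzoquinone | O=C1C=C(Cl)C(=O)C(-c2c[nH]c3ccccc23)=C1Cl | intermediate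
8 | 2,5-dichloro-3-(1H-indol-3-yl)-6-[5-(3-methylbut-2-en-1-yl)-1H-indol-3-yl]benzene-1,4-diol | Oc1c(Cl)c(-c2c[nH]c3ccccc23)c(O)c(Cl)c1-c1c[nH]c2ccc(CC=C(C)C)cc12 | intermediate
9 | 2,5-dichloro-3-(1H-indol-3-yl)-6-[5-(3-methylbut-2-en-1-yl)-1H-indol-3-yl]-1,4-benzoquinone | O=C1C(Cl)=C(-c2c[nH]c3ccccc23)C(=O)C(Cl)=C1-c1c[nH]c2ccc(CC=C(C)C)cc12 | intermediate
10 | 2,5-dimethoxy-3-(1H-indol-3-yl)-6-[5-(3-methylbut-2-en-1-yl)-1H-indol-3-yl]-1,4-benzoquinone | COC1=C(-c2c[nH]c3ccccc23)C(=O)C(OC)=C(-c2c[nH]c3ccc(CC=C(C)C)cc23)C1=O | intermediate
11 | 2-(1H-indol-3-yl)-3,4,6-trimethoxy-5-[5-(3-methylbut-2-en-1-yl)-1H-indol-3-yl]phenyl dimethyl phosphate (drawn as one O-regioisomer; the isomer with phosphate and new methyl ether exchanged forms alongside and converges on 13) | COc1c(OC)c(-c2c[nH]c3ccccc23)c(OP(=O)(OC)OC)c(OC)c1-c1c[nH]c2ccc(CC=C(C)C)cc12 | intermediate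
12 | sodium 2-(1H-indol-3-yl)-3,4,6-trimethoxy-5-[5-(3-methylbut-2-en-1-yl)-1H-indol-3-yl]phenolate (same regioisomer note as 11) | [Na+].COc1c(OC)c(-c2c[nH]c3ccccc23)c([O-])c(OC)c1-c1c[nH]c2ccc(CC=C(C)C)cc12 | intermediate
13 | 3-[4-(1H-indol-3-yl)-2,3,5,6-tetramethoxyphenyl]-5-(3-methylbut-2-en-1-yl)-1H-indole | COc1c(OC)c(-c2c[nH]c3ccc(CC=C(C)C)cc23)c(OC)c(OC)c1-c1c[nH]c2ccccc12 | target

**Step count and risks**

Total step count: 4. Longest linear sequence: 3 steps (steps 2, 3, 4 from indole and the dichloroquinone; equally steps 1, 3, 4 from 5-bromoindole).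

The three steps most likely to fail:

Step 4 (the proposed new reaction). The electron-rich, fully substituted quinone 10 may react too slowly with P(OMe)3, the phosphite may attack a methoxy-bearing carbon instead of oxygen, or a little base left at the capping stage may cause indole N-methylation. The fallback uses only known chemistry; it sets out from 9 and comes back at 13. NaOMe in THF/MeOH converts 9 into the dimethoxyquinone 10, which is now isolated. Na2S2O4 in THF/water reduces 10 to 2,5-dimethoxy-3-(1H-indol-3-yl)-6-[5-(3-methylbut-2-en-1-yl)-1H-indol-3-yl]benzene-1,4-diol F1. F1 is kept under argon and methylated on both phenols with Me2SO4 and K2CO3 in refluxing acetone, conditions that leave the indole N–H alone, to give 13.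

Step 3. The quinone 7 is deactivated by its indole donor, so the addition of the valuable prenylindole in acetic acid may be slow, and DDQ could attack the prenyl group. The fallback avoids acid and DDQ altogether; it sets out from 4 and comes back at 9. Indole 4 and bought chloranil (2,3,5,6-tetrachloro-1,4-benzoquinone) react with Cs2CO3 in MeCN by addition–elimination at a C–Cl carbon to give 2,3,5-trichloro-6-(1H-indol-3-yl)-1,4-benzoquinone F2. A second base-mediated substitution with 3 then replaces the chloride para to the first indole (the position that the push–pull donation of the first indole deactivates least) and gives 9 directly at the quinone oxidation level.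

Step 1. The Stille coupling may give some branched (reverse-prenyl) isomer, and tin residues can be hard to remove. The fallback builds the prenyl group in two stages from an allyl group, where no regiochemistry question arises; it sets out from 1 and comes back at 3. Suzuki–Miyaura coupling of 1 with allylboronic acid pinacol ester (Pd(dppf)Cl2, CsF, THF, reflux) gives 5-allyl-1H-indole F3. Cross-metathesis of F3 with excess 2-methyl-2-butene (second-generation Grubbs catalyst, CH2Cl2, 40 °C) then gives 3.

**Further compounds**

F1 | step 4 | 2,5-dimethoxy-3-(1H-indol-3-yl)-6-[5-(3-methylbut-2-en-1-yl)-1H-indol-3-yl]benzene-1,4-diol | COc1c(O)c(-c2c[nH]c3ccc(CC=C(C)C)cc23)c(OC)c(O)c1-c1c[nH]c2ccccc12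
F2 | step 3 | 2,3,5-trichloro-6-(1H-indol-3-yl)-1,4-benzoquinone | O=C1C(Cl)=C(Cl)C(=O)C(Cl)=C1-c1c[nH]c2ccccc12
F3 | step 1 | 5-allyl-1H-indole | C=CCc1ccc2[nH]ccc2c1
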